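## Retrosynthetic overview

1. The target is epigallocatechin-(4β→8)-catechin (upper unit 2R,3R,4R; lower unit 2R,3S). The last operation is global hydrogenolysis of a nona-O-benzyl dimer.
2. The interflavan C4–C8 bond is traced back to a C4 cation equivalent, a 4β-alkoxy ether of perbenzylated epigallocatechin. Perbenzylated catechin serves as the C8 nucleophile.
3. Key disconnection: the C4–O bond of that ether. It is made by direct DDQ-mediated anodic C4–H alkoxylation with 2-ethoxyethanol (the new step), and everything downstream depends on it.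
4. Each benzyl ether comes in one step from a commercial flavan-3-ol. These supply C2 and C3 of both units, and C4 is set by substrate control.
5. Ring order: no ring is built. Rings A, C, B (upper unit) and D, F, E (lower unit) are carried through intact.

Assumption: (−)-epigallocatechin (a green-tea isolate) and (+)-catechin are taken as inexpensive commercial chemicals available in multigram lots.

## Route

Step 1
Reactants: 1 (−)-epigallocatechin; 2 benzyl bromide
Product: 3 penta-O-benzyl-(−)-epigallocatechin (benzyl ethers at O5, O7, O3', O4', O5'; 3-OH free; 2R,3R)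
Conditions: BnBr (5.5 equiv), K2CO3 (6 equiv), DMF, Ar, 0 °C to rt, 24 h
Reagents that add atoms: benzyl bromide, BrCc1ccccc1
Why: Williamson ether synthesis in which K2CO3 deprotonates only the five phenols and not the secondary 3-OH, so C2 and C3 are untouched, while argon and low temperature suppress pyrogallol autoxidation and C2 epimerisation.

Step 2
Reactants: 4 (+)-catechin; 2 benzyl bromide
Product: 5 tetra-O-benzyl-(+)-catechin (benzyl ethers at O5, O7, O3', O4'; 3-OH free; 2R,3S)
Conditions: BnBr (4.4 equiv), K2CO3 (5 equiv), DMF, Ar, 0 °C to rt, 24 h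
Reagents that add atoms: benzyl bromide, BrCc1ccccc1
Why: Williamson ether synthesis selective for the four phenols with C2 and C3 untouched, needed because the benzylated ring D later couples only at C8, which the free phenol would not guarantee.

Step 3
Reactants: 3 penta-O-benzyl-(−)-epigallocatechin; 6 ethylene glycol monoethyl ether (2-ethoxyethanol)
Product: 7 penta-O-benzyl-4β-(2-ethoxyethoxy)epigallocatechin (2R,3R,4S; 3-OH free)
Conditions: DDQ (20 mol %), 6 (5 equiv), 2,6-lutidine (2.2 equiv), nBu4NBF4 (0.1 M), 4 Å MS, CH2Cl2, H-cell with glass frit, reticulated vitreous carbon anode at +0.75 V vs SCE, Pt cathode in 2,6-lutidinium BF4/nBu4NBF4/CH2Cl2, 2.1 F/mol, rt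
Reagents that add atoms: 2-ethoxyethanol, CCOCCO
Why: Proposed new method: DDQ-mediated indirect anodic C(sp3)–H alkoxylation of a flavan-3-ol, in which DDQ takes the C4 hydride of ring C to give the benzylic cation stabilised by O5, O7 and O1 (the ArOCH2Ph and C2–H sites give much poorer cations and are left alone), 2-ethoxyethanol adds from the β face anti to the axial 3α-OH and the 2α-aryl group to form the C4–O bond as the 3,4-trans (4S) ether, and DDQH2 is re-oxidised at the anode about 0.5 V below the oxidation onset of the benzylated arenes while lutidinium carries the two protons to the cathode as H2, so only a low standing DDQ concentration meets the product and over-oxidation is curbed; the closest known reaction types are the stoichiometric DDQ C4-alkoxylation of benzylated flavan-3-ols and quinone-mediated indirect electrolysis of simple benzylic substrates.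

Step 4
Reactants: 7 penta-O-benzyl-4β-(2-ethoxyethoxy)epigallocatechin; 5 tetra-O-benzyl-(+)-catechin
Product: 8 nona-O-benzyl-epigallocatechin-(4β→8)-catechin (upper unit 2R,3R,4R; lower unit 2R,3S; both 3-OH free)
Conditions: 5 (1.5 equiv), Yb(OTf)3 (20 mol %), CH2Cl2, rt, 6 h
Reagents that add atoms: none
Why: Lewis-acid SN1 Friedel–Crafts alkylation in which Yb(OTf)3 chelates and ionises the 2-ethoxyethoxy group and the C4 cation is attacked by C8 of 5 (the most nucleophilic and least hindered ring D position) from the β face anti to the 3α-OH and 2α-aryl groups, which sets the 4R (3,4-trans) stereocentre as is general for 2,3-cis flavanyl cations.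

Step 5
Reactants: 8 nona-O-benzyl-epigallocatechin-(4β→8)-catechin
Product: 9 epigallocatechin-(4β→8)-catechin (target, CNP0225927.1)
Conditions: H2 (1 atm), Pd(OH)2/C (20 wt %), THF/MeOH/H2O (20:1:1), rt, 4 h; filter under Ar, lyophilise
Reagents that add atoms: none
Why: Catalytic hydrogenolysis cleaves the nine aryl benzyl ethers under conditions that leave the C4–C8 bond, the ring C and ring F ethers and all five stereocentres intact in the proanthocyanidin series.

## Compound list

1 | (−)-epigallocatechin (2R,3R) | Oc1cc(O)c2c(c1)O[C@H](c1cc(O)c(O)c(O)c1)[C@H](O)C2 | starting material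
2 | benzyl bromide | BrCc1ccccc1 | starting material
3 | penta-O-benzyl-(−)-epigallocatechin (2R,3R) | c1ccccc1COc1cc(OCc2ccccc2)c2c(c1)O[C@H](c1cc(OCc3ccccc3)c(OCc3ccccc3)c(OCc3ccccc3)c1)[C@H](O)C2 | intermediate
4 | (+)-catechin (2R,3S) | Oc1cc(O)c2c(c1)O[C@H](c1ccc(O)c(O)c1)[C@@H](O)C2 | starting material
5 | tetra-O-benzyl-(+)-catechin (2R,3S) | c1ccccc1COc1cc(OCc2ccccc2)c2c(c1)O[C@H](c1ccc(OCc3ccccc3)c(OCc3ccccc3)c1)[C@@H](O)C2 | intermediate
6 | 2-ethoxyethanol | CCOCCO | starting material
7 | penta-O-benzyl-4β-(2-ethoxyethoxy)epigallocatechin (2R,3R,4S) | c1ccccc1COc1cc(OCc2ccccc2)c2c(c1)O[C@H](c1cc(OCc3ccccc3)c(OCc3ccccc3)c(OCc3ccccc3)c1)[C@H](O)[C@H]2OCCOCC | intermediate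
8 | nona-O-benzyl-epigallocatechin-(4β→8)-catechin | c1ccccc1COc1cc(OCc2ccccc2)c2c(c1)O[C@H](c1cc(OCc3ccccc3)c(OCc3ccccc3)c(OCc3ccccc3)c1)[C@H](O)[C@H]2c1c(OCc2ccccc2)cc(OCc2ccccc2)c2c1O[C@H](c1ccc(OCc3ccccc3)c(OCc3ccccc3)c1)[C@@H](O)C2 | intermediate
9 | epigallocatechin-(4β→8)-catechin | Oc1cc(O)c2c(c1)O[C@H](c1cc(O)c(O)c(O)c1)[C@H](O)[C@H]2c1c(O)cc(O)c2c1O[C@H](c1ccc(O)c(O)c1)[C@@H](O)C2 | target

## Step count and risks

Total steps: 5. Longest linear sequence: 4 (1 → 3 → 7 → 8 → 9).

**Step 3 (new step).**
- Risks: DDQ may turn over slowly at 20 mol %. Acid may build up at the anode, re-ionise 7 and cause self-condensation. A second oxidation at C4 is also possible.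
- Fallback (known chemistry): it sets out from 3 and drops electrolysis and catalysis altogether.
- 3 is oxidised with stoichiometric DDQ (2 equiv) in CH2Cl2 in the presence of ethylene glycol. This gives penta-O-benzyl-4β-(2-hydroxyethoxy)epigallocatechin F1.
- F1 is condensed with 5 (4 equiv) under TiCl4 in CH2Cl2/THF at 0 °C. The fallback comes back to the route at 8.

**Step 4.**
- Risks: 7 may self-condense through its own ring A. 8 may react further to give trimers. The hard Lewis acid may re-ionise the new interflavan bond.
- Fallback: it sets out from 7 and changes the leaving group from oxygen to sulfur.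
- 7 is treated with the aluminium thiolate made from AlMe3 and 2-mercaptobenzothiazole in CH2Cl2. This gives penta-O-benzyl-4β-(benzothiazol-2-ylthio)epigallocatechin F2.
- F2 is activated chemoselectively at sulfur with the thiophilic salt AgBF4 in THF/CH2Cl2 at 0 °C in the presence of 5. The C–C bond already formed is not touched. The fallback comes back at 8.

**Step 1.**
- Risks: the free pyrogallol under base may autoxidise, ring A may be C-benzylated, and C2 may epimerise.
- Fallback: it sets out from 1 and never exposes the free polyphenol to base.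
- 1 is peracetylated (Ac2O, pyridine, rt) to (−)-epigallocatechin hexaacetate F3.
- F3 undergoes stepwise in situ deacetylation–benzylation (NaH, BnBr, DMF, slow addition of water at 0 °C). Each phenoxide is capped as soon as it is unmasked, giving penta-O-benzyl-(−)-epigallocatechin 3-O-acetate F4.
- Methanolysis of F4 (K2CO3, MeOH/THF, rt) comes back to the route at 3.

## Further compounds

F1 | step 3 | penta-O-benzyl-4β-(2-hydroxyethoxy)epigallocatechin | c1ccccc1COc1cc(OCc2ccccc2)c2c(c1)O[C@H](c1cc(OCc3ccccc3)c(OCc3ccccc3)c(OCc3ccccc3)c1)[C@H](O)[C@H]2OCCO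
F2 | step 4 | penta-O-benzyl-4β-(benzothiazol-2-ylthio)epigallocatechin | c1ccccc1COc1cc(OCc2ccccc2)c2c(c1)O[C@H](c1cc(OCc3ccccc3)c(OCc3ccccc3)c(OCc3ccccc3)c1)[C@H](O)[C@H]2Sc1nc2ccccc2s1
F3 | step 1 | (−)-epigallocatechin hexaacetate | CC(=O)Oc1cc(OC(C)=O)c2c(c1)O[C@H](c1cc(OC(C)=O)c(OC(C)=O)c(OC(C)=O)c1)[C@H](OC(C)=O)C2
F4 | step 1 | penta-O-benzyl-(−)-epigallocatechin 3-O-acetate | c1ccccc1COc1cc(OCc2ccccc2)c2c(c1)O[C@H](c1cc(OCc3ccccc3)c(OCc3ccccc3)c(OCc3ccccc3)c1)[C@H](OC(C)=O)C2
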